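## Structural features

The target is a linear flavan trimer: an upper (2S,4R)-4',7-dihydroxyflavan is bonded through C4 to C8 of a middle (2R,3R,4S)-epiafzelechin unit, whose C4 is bonded to C8 of a lower (2R,3R)-epiafzelechin. Each unit is a chroman (benzo ring A fused to pyran ring C) with a 4-hydroxyphenyl ring B on C2; both interflavan bonds lie on the β face, so the upper pyran is 2,4-trans and the middle pyran is 2,3-cis-3,4-trans. There are seven stereocentres: C2 and C4 of the upper unit, the contiguous C2, C3 and C4 of the middle unit, and the cis pair C2 and C3 of the lower unit. The fragile parts are the nine free phenols (air and base), the two diarylmethine C4–C8 bonds to phloroglucinol-type rings (cleaved by protic acid) and the three C2–O1 benzylic ethers that stand para to oxygen (acid-promoted ring opening and epimerisation). The real difficulty is the middle unit: its ring A is hexasubstituted, C8 carries the upper flavan, and C4 is a crowded methine wedged between C5–O of its own ring A and the 2,6-dioxygenated lower ring A, with the C3 hydroxyl trans to it. The key step exploits that middle C4 is at once bonded to C4a of middle ring A, benzylic to lower ring A (through lower C8) and vicinal and trans to the C3 oxygen, which is the pattern left when a trans C3–C4 epoxide is opened at C4, with inversion, by C4a of an aryl ether tethered through O1–C2.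

## Logic of the disconnections

23 from 22. The nine O–CH2Ph bonds are cut. One kind of protecting group on every phenol and on the lower C3 oxygen lets a single neutral hydrogenolysis finish the synthesis, so the free polyphenol never meets acid or base. The forward step must spare the benzylic C2–O1 bonds and the C4–C8 bonds; the middle C3 hydroxyl needs no protection.

22 from 21. The middle C4–C4a bond is cut. This removes ring C, one skeletal bond and the C4 stereocentre at once and turns the three contiguous middle stereocentres into a trans-epoxide plus one ether-bearing carbon. The forward step must open the epoxide at C4 in the 6-endo sense with anti attack, and the aryloxy carbon must be syn (threo) to the epoxide so that the new pyran is 2,3-cis.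

21 from 15 and 20. The O1–C2 ether bond is cut. This divides the molecule into two halves of comparable size, and the bond can be made with inversion from a secondary alcohol. The demand is a clean SN2 etherification at a para-oxygenated benzylic carbinol by a phenol with one bulky ortho substituent, and the carbinol of 15 must be anti to the epoxide.

15 from 14 and 14 from 13. The carbinol C–H bond and then the two epoxide C–O bonds are cut. An E-enone is the simplest carrier of C2, C3 and C4, a trans-epoxy ketone is reachable from it under catalyst control, and chelation-controlled reduction of such ketones gives the anti alcohol. The demands are facial control in the epoxidation of a hindered, donor-substituted enone and survival of the sensitive epoxide during reduction.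

13 from 11 and 12. The Cα=Cβ bond is cut (aldol condensation). The lower unit and the middle ring B become separate, simple pieces. The forward step needs a di-ortho-substituted aldehyde to condense and the flavan stereocentres to be inert to hydroxide.

11 from 8, 8 from 7 and 7 from 6. The C8–CHO bond, the C8–Br bond and the O3–benzyl bond are cut in turn. C8 is the site where 5,7-di-O-alkyl flavans are halogenated, so a one-carbon handle can be placed there late. The demands are C8 over C6 selectivity and a bromine–lithium exchange that is faster than attack on benzyl ethers.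

6 from 5 and 5 from 3 and 4. The lower C4–C4a bond and then the O1–C2 bond are cut, the same two disconnections as in the middle unit in their simplest form. Both lower stereocentres then come from one small epoxy alcohol, and the sequence rehearses the key step. The demands are a 6-endo opening at a primary epoxide carbon without benzylic bias and inversion in the etherification.

3 from 2 and 2 from 1. The epoxide C–O bonds and then the C1–vinyl bond are cut. A racemic allylic alcohol from a one-step addition is resolved and epoxidised in one operation. The demand is high enantiomer discrimination and erythro selectivity; half of the material is given up at the cheapest point.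

20 from 19 and 4. The bond between upper C4 and the aryl carbon that becomes middle C8 is cut. A flavan-4-ol ionises readily to a C4 cation, and the upper C4 stereocentre follows from attack anti to the 2-aryl group. The forward step must alkylate 4 ortho, not para, to its hydroxyl and must stop at monoalkylation.

19 from 18, 18 from 17 and 17 from 16 and 1. The C4–H bond, the O1–C2 bond and the Cα=Cβ bond are cut. The flavanone is two classical steps from catalogue compounds, and its reduction can be made to select the 2S enantiomer. The demand is a high rate difference between the flavanone enantiomers in the transfer hydrogenation.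

## Other disconnections considered

Alternative 1: The cut goes through middle ring A itself (C8–C8a and C6–C7, with C4a–C8a closed in the final electrocyclisation). In the forward sense the 2,4-trans flavan-4-yl siloxyalkyne A1 is heated with the 4-cinnamylcyclobutenone A2 (Danheiser benzannulation) and should give the phenol A3. A3 already has the upper flavan on C8, a free C8a hydroxyl, silyl on the C7 oxygen, benzyl on the C5 oxygen and, on C4a, the cinnamyl chain that holds C4, C3, C2 and ring B.
- In its favour: the substitution pattern of ring A follows from the mechanism and the three ring A oxygens emerge differentiated. On regiocontrol of ring A it is the better plan, because the chosen route depends on ortho selectivity when 4 is alkylated in step 14.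
- Against it here: the step sets no stereocentre and closes no pyran. From A3 the middle unit still needs an asymmetric oxidation of the alkene, a stereospecific C2–O1 closure, activation of C4 and a separate C4–C8 coupling with the lower unit. A1 needs its propargylic 2,4-trans centre made beforehand, and the silyl ether needs its own removal.
- Comparison: structurally it solves the arene, whereas the chosen plan solves the heterocycle and the C4 stereocentre. Mechanistically it is a neutral pericyclic cascade, equal or gentler toward acid-labile bonds but run hot, against a cationic closure at low temperature. In step economy it is clearly longer after its key step, where the chosen plan needs one more step.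

Alternative 2: The cut is the C4a–C5 bond of lower ring A. In the forward sense base converts the dihydropyranone keto ester A4 into its extended enolate, whose ring carbon (the future C4a) acylates the terminal methyl ester (Dieckmann closure); enolisation should give the 5,7-dihydroxyflavanone A5, already joined through C8 to the middle unit.
- In its favour: lower ring A is grown exactly at the carbon that bears the interflavan bond, so C8 against C6 is not a question. This is equal to or better than the chosen plan, which takes that regiochemistry from the selectivity of bromination in step 6.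
- Against it here: A5 is a flavanone, so the lower unit still needs removal of the C4 carbonyl and introduction of a cis C3 hydroxyl, a multi-step redox sequence on a large molecule. The base can open the dihydropyranone by retro-oxa-Michael reaction and scramble lower C2, and the carbon that becomes C8 in A4 is an epimerisable centre next to middle C4. The hard problem, the middle C4 stereocentre, is left to the making of A4.
- Comparison: structurally it builds a benzene ring and leaves both pyran problems open. Mechanistically it uses an anionic condensation in which the benzyl ethers are safe, against a cationic closure that must be kept cold. In step economy it is the longest of the plans after its key step.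

Alternative 3: The cut removes O1–C2 and C3–C4 of middle ring C together. In the forward sense acid ionises the diaryl carbinol A6 to the ortho-quinone methide A7, which should add the Z enol acetate A8 in an inverse-demand hetero-Diels–Alder reaction to give the protected trimer A9 with an acetate on middle C3.
- In its favour: it is the most convergent plan, since ring C, one C–O and one C–C bond and the C3 oxygen arrive in one step and the Z alkene translates into the 2,3-cis relationship. For construction of ring C it is better in step count than the chosen plan, which spends two steps (15 and 16) on the same ring.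
- Against it here: C2, C3 and C4 are created at once with only the remote upper and lower units to bias the face, so absolute control is not secured. The two donors of A8 (acetoxy and 4-benzyloxyphenyl) polarise the alkene in opposite senses, which puts the regiochemistry at risk. The 3,4-trans outcome depends on both the geometry of A7 and the endo or exo approach, and the acetate needs an extra hydrolysis before hydrogenolysis.
- Comparison: structurally both plans close the same ring from pieces of similar complexity, A6 being about as demanding as 13. Mechanistically the cycloaddition is concerted and transfers alkene geometry but has no element that fixes absolute configuration, while the chosen plan sets C3 and C4 by a catalyst, C2 by chelation and inversion, and C4 again by inversion. In step economy alternative 3 is equal or slightly shorter, at the price of stereochemical reliability.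

Key step: step 16

Remark: 3,5-bis(benzyloxy)phenol (4) and 4'-(benzyloxy)-2'-hydroxyacetophenone (16) are taken as catalogue compounds; otherwise they follow from phloroglucinol and 2',4'-dihydroxyacetophenone by routine O-benzylation, which is not counted.

## Route

Step 1
Reactants: 1 4-(benzyloxy)benzaldehyde
Product: 2 (±)-1-[4-(benzyloxy)phenyl]prop-2-en-1-ol
Conditions: CH2=CHMgBr, THF, 0 °C; aq NH4Cl
Reagents that add atoms: vinylmagnesium bromide, C=C[Mg]Br
Why: Grignard 1,2-addition to the aldehyde; the racemic secondary allylic alcohol is the substrate needed for the kinetic resolution of step 2.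

Step 2
Reactants: 2 (±)-1-[4-(benzyloxy)phenyl]prop-2-en-1-ol
Product: 3 (S)-[4-(benzyloxy)phenyl][(R)-oxiran-2-yl]methanol (anti, erythro)
Conditions: Ti(OiPr)4 (cat.), L-(+)-DIPT, t-BuOOH (0.55 equiv), 4 Å sieves, CH2Cl2, −20 °C, stopped near 45% conversion
Reagents that add atoms: tert-butyl hydroperoxide, CC(C)(C)OO
Why: Sharpless kinetic resolution: with Ti(OiPr)4 and the L-(+)-tartrate the (R)-enantiomer of 2 should be epoxidised much faster than the (S)-enantiomer, which is left behind, and oxygen is delivered so that the erythro (anti) epoxy alcohol forms; both stereocentres of 3 are thus set by the reagent. The conversion is held below one half to keep the product enantiomerically pure, and the cold, sieve-dried medium protects the electron-rich benzylic carbinol.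

Step 3
Reactants: 3 (S)-[4-(benzyloxy)phenyl][(R)-oxiran-2-yl]methanol; 4 3,5-bis(benzyloxy)phenol
Product: 5 (R)-2-{(R)-[4-(benzyloxy)phenyl][3,5-bis(benzyloxy)phenoxy]methyl}oxirane (syn, threo)
Conditions: PPh3, DIAD, THF, 0 °C → rt
Reagents that add atoms: none
Why: Mitsunobu etherification with SN2 inversion at the carbinol turns the anti epoxy alcohol into the syn aryl glycidyl ether; the phenol is acidic enough for the betaine, and the neighbouring epoxide oxygen disfavours ionisation of the benzylic oxyphosphonium.

Step 4
Reactants: 5 (R)-2-{(R)-[4-(benzyloxy)phenyl][3,5-bis(benzyloxy)phenoxy]methyl}oxirane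
Product: 6 (2R,3R)-5,7-bis(benzyloxy)-2-[4-(benzyloxy)phenyl]chroman-3-ol (4',5,7-tri-O-benzyl-(−)-epiafzelechin)
Conditions: AuCl3 (5 mol %), AgOTf (15 mol %), ClCH2CH2Cl, rt
Reagents that add atoms: none
Why: Intramolecular Friedel–Crafts epoxy-arene cycloalkylation: the oxophilic cationic catalyst from AuCl3 and AgOTf activates the epoxide, and one of the two equivalent carbons ortho to the ether oxygen opens it at the terminal carbon in the 6-endo mode to give the chroman-3-ol. C2 and C3 are untouched, so the syn ether gives the 2,3-cis (epi) series.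

Step 5
Reactants: 6 (2R,3R)-5,7-bis(benzyloxy)-2-[4-(benzyloxy)phenyl]chroman-3-ol
Product: 7 (2R,3R)-3,5,7-tris(benzyloxy)-2-[4-(benzyloxy)phenyl]chromane (tetra-O-benzyl-(−)-epiafzelechin)
Conditions: NaH, BnBr, n-Bu4NI (cat.), DMF, 0 °C → rt
Reagents that add atoms: benzyl bromide, BrCc1ccccc1
Why: Williamson etherification of the secondary alkoxide; the benzyl ether masks the one alcohol that would compete in the Mitsunobu reaction of step 15 and leaves with the others in step 17.

Step 6
Reactants: 7 (2R,3R)-3,5,7-tris(benzyloxy)-2-[4-(benzyloxy)phenyl]chromane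
Product: 8 (2R,3R)-3,5,7-tris(benzyloxy)-2-[4-(benzyloxy)phenyl]-8-bromochromane
Conditions: NBS, CH2Cl2, −78 °C → rt
Reagents that add atoms: N-bromosuccinimide, O=C1CCC(=O)N1Br
Why: Electrophilic aromatic bromination; in 5,7-di-O-alkyl flavans C8, flanked by the ring oxygen, is more accessible than C6 between two benzyloxy groups, so monobromination at C8 is expected.

Step 7
Reactants: 8 (2R,3R)-3,5,7-tris(benzyloxy)-2-[4-(benzyloxy)phenyl]-8-bromochromane
Product: 11 (2R,3R)-3,5,7-tris(benzyloxy)-2-[4-(benzyloxy)phenyl]chromane-8-carbaldehyde, via 8-lithiochromane 9 (not isolated), via lithium hemiaminal alkoxide 10 (not isolated)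
Conditions: n-BuLi, THF, −78 °C; DMF, −78 → 0 °C; aq NH4Cl
Reagents that add atoms: N,N-dimethylformamide, CN(C)C=O
Why: Bromine–lithium exchange is faster than deprotonation of benzyl ethers at −78 °C, and formylation of the aryllithium with DMF (Bouveault aldehyde synthesis) gives the aldehyde once the hemiaminal alkoxide is hydrolysed.

Step 8
Reactants: 11 (2R,3R)-3,5,7-tris(benzyloxy)-2-[4-(benzyloxy)phenyl]chromane-8-carbaldehyde; 12 4'-(benzyloxy)acetophenone
Product: 13 (E)-1-[4-(benzyloxy)phenyl]-3-{(2R,3R)-3,5,7-tris(benzyloxy)-2-[4-(benzyloxy)phenyl]chroman-8-yl}prop-2-en-1-one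
Conditions: KOH, EtOH/THF, rt
Reagents that add atoms: none
Why: Claisen–Schmidt condensation: the aldehyde has no α-hydrogen, so only the acetophenone enolises, and E1cB dehydration gives the E-enone; the flavan stereocentres are not base-labile.

Step 9
Reactants: 13 (E)-1-[4-(benzyloxy)phenyl]-3-{(2R,3R)-3,5,7-tris(benzyloxy)-2-[4-(benzyloxy)phenyl]chroman-8-yl}prop-2-en-1-one
Product: 14 [4-(benzyloxy)phenyl]{(2R,3S)-3-[(2R,3R)-3,5,7-tris(benzyloxy)-2-(4-benzyloxyphenyl)chroman-8-yl]oxiran-2-yl}methanone
Conditions: poly-L-leucine, urea·H2O2, DBU, THF, rt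
Reagents that add atoms: urea–hydrogen peroxide, OO.NC(N)=O
Why: Juliá–Colonna epoxidation: hydroperoxide adds in conjugate fashion inside the helical poly-L-leucine, which for chalcones delivers the (2R,3S) trans-epoxy ketone, and ring closure of the peroxy enolate keeps the trans geometry. The catalyst, not the remote lower unit, should control the face, and any minor epoxide is a diastereomer that can be removed by chromatography.

Step 10
Reactants: 14 [4-(benzyloxy)phenyl]{(2R,3S)-3-[(2R,3R)-3,5,7-tris(benzyloxy)-2-(4-benzyloxyphenyl)chroman-8-yl]oxiran-2-yl}methanone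
Product: 15 (S)-[4-(benzyloxy)phenyl]{(2S,3S)-3-[(2R,3R)-3,5,7-tris(benzyloxy)-2-(4-benzyloxyphenyl)chroman-8-yl]oxiran-2-yl}methanol (anti, erythro; the epoxide is spatially unchanged from 14)
Conditions: Zn(BH4)2, Et2O/THF, −78 → −20 °C; aq NaHCO3
Reagents that add atoms: none
Why: Chelation-controlled reduction: Zn(BH4)2 bridges the carbonyl and epoxide oxygens and hydride attacks the less hindered face of the chelate, which gives the anti (erythro) epoxy alcohol and so sets the carbinol centre that becomes middle C2 after inversion. The aprotic, near-neutral medium and cold basic quench spare the acid-sensitive epoxide.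

Step 11
Reactants: 16 4'-(benzyloxy)-2'-hydroxyacetophenone; 1 4-(benzyloxy)benzaldehyde
Product: 17 (E)-1-[4-(benzyloxy)-2-hydroxyphenyl]-3-[4-(benzyloxy)phenyl]prop-2-en-1-one
Conditions: KOH, EtOH, rt
Reagents that add atoms: none
Why: Claisen–Schmidt condensation of the methyl ketone with the non-enolisable aldehyde gives the E-2'-hydroxychalcone.

Step 12
Reactants: 17 (E)-1-[4-(benzyloxy)-2-hydroxyphenyl]-3-[4-(benzyloxy)phenyl]prop-2-en-1-one
Product: 18 (±)-7-(benzyloxy)-2-[4-(benzyloxy)phenyl]chroman-4-one
Conditions: NaOAc, EtOH/H2O, reflux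
Reagents that add atoms: none
Why: Base-mediated intramolecular oxa-Michael addition of the phenoxide to the enone closes the pyranone and gives the racemic flavanone; unchanged 17 is recycled.

Step 13
Reactants: 18 (±)-7-(benzyloxy)-2-[4-(benzyloxy)phenyl]chroman-4-one
Product: 19 (2S,4S)-7-(benzyloxy)-2-[4-(benzyloxy)phenyl]chroman-4-ol (2,4-cis)
Conditions: RuCl[(S,S)-TsDPEN](p-cymene) (1 mol %), HCO2H/Et3N (5:2), EtOAc, rt, stopped near 50% conversion
Reagents that add atoms: none
Why: Noyori–Ikariya asymmetric transfer hydrogenation run as a kinetic resolution: the (S,S) catalyst delivers hydride to form the 4S carbinol, which is matched with axial attack on the 2S flavanone, so the 2S enantiomer is reduced to the 2,4-cis alcohol. The 2R enantiomer of 18 is left, and base can racemise it through 17 for recycling.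

Step 14
Reactants: 19 (2S,4S)-7-(benzyloxy)-2-[4-(benzyloxy)phenyl]chroman-4-ol; 4 3,5-bis(benzyloxy)phenol
Product: 20 3,5-bis(benzyloxy)-2-{(2S,4R)-7-(benzyloxy)-2-[4-(benzyloxy)phenyl]chroman-4-yl}phenol (2,4-trans)
Conditions: BF3·OEt2 (0.2 equiv), 4 (3 equiv), CH2Cl2, −40 → 0 °C
Reagents that add atoms: none
Why: Friedel–Crafts alkylation through the flavan C4 cation, which is stabilised by the ring oxygen and the 7-benzyloxy group; the phenol should attack through the carbon ortho to its hydroxyl, the less hindered of its nucleophilic carbons, and axially anti to the equatorial 2-aryl group, giving the 2,4-trans product. C2 is untouched, and excess 4 limits double alkylation.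

Step 15
Reactants: 15 (S)-[4-(benzyloxy)phenyl]{(2S,3S)-3-[(2R,3R)-3,5,7-tris(benzyloxy)-2-(4-benzyloxyphenyl)chroman-8-yl]oxiran-2-yl}methanol; 20 3,5-bis(benzyloxy)-2-{(2S,4R)-7-(benzyloxy)-2-[4-(benzyloxy)phenyl]chroman-4-yl}phenol
Product: 21 aryl ether precursor: the (R)-configured carbon bearing 4-(benzyloxy)phenyl and the (2R,3S)-3-[(2R,3R)-3,5,7-tris(benzyloxy)-2-(4-benzyloxyphenyl)chroman-8-yl]oxiran-2-yl group is bonded to the phenolic oxygen of 20 (syn, threo)
Conditions: PPh3, DIAD, toluene, 0 °C → rt
Reagents that add atoms: none
Why: Mitsunobu etherification with inversion at the carbinol converts the anti epoxy alcohol into the syn aryl ether required for a 2,3-cis pyran. The epoxide survives these neutral conditions and its inductive effect disfavours ionisation of the benzylic oxyphosphonium; the product is purified on base-washed silica.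

Step 16
Reactants: 21 aryl ether precursor (syn epoxy aryl ether carrying the upper flavan on the phenoxy ring and the lower unit on the epoxide)
Product: 22 nona-O-benzyl trimer with free middle 3-OH: (2S,4R)-4',7-di-O-benzylflavan-(4β→8)-(2R,3R,4S)-4',5,7-tri-O-benzylepiafzelechin-(4β→8)-(2R,3R)-3,4',5,7-tetra-O-benzylepiafzelechin
Conditions: BF3·OEt2 (0.3 equiv), CH2Cl2 (0.002 M), −78 °C; Et3N quench
Reagents that add atoms: none
Why: BF3 binds the epoxide oxygen and the C4–O bond, benzylic to the 2,4,6-trioxygenated lower ring A, stretches toward an ion pair; C4a of the tethered ring, activated by three oxygens, attacks C4 from the side opposite the departing oxygen, an intramolecular Friedel–Crafts alkylation of the epoxy-arene type known to convert aryl glycidyl ethers into trans-4-arylchroman-3-ols. Ring C closes in the 6-endo mode: both epoxide carbons become ring members and the C3 oxygen is released as the free hydroxyl. The one new stereocentre, C4, is fixed by inversion at the trans-epoxide carbon, which gives the 3,4-trans relationship; C2 (steps 10 and 15) and C3 (step 9) are untouched, so the 2,3-cis-3,4-trans pattern results. If the opening goes as far as a free cation, minimising allylic strain between the C3 substituents and the ortho oxygens of the lower ring puts C2 and its tethered arene on the face anti to the C3 oxygen, so the same isomer is expected. Endo attack at C4 over exo attack at C3 (five-membered ring) is secured by the cation-stabilising aryl group on C4. There is no regiochemical choice on ring A, because C8 is occupied by the upper flavan and the only other free carbon is para to the ether oxygen and cannot reach. The step needs ring closure to outrun 1,2-hydride shift to a benzyl ketone and ionisation of the C2–O aryl ether; low temperature, substoichiometric acid, high dilution and the strongly nucleophilic, pre-positioned arene serve this.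

Step 17
Reactants: 22 nona-O-benzyl trimer with free middle 3-OH
Product: 23 (2S,4R)-4',7-dihydroxyflavan-(4β→8)-(2R,3R,4S)-epiafzelechin-(4β→8)-(2R,3R)-epiafzelechin (CNP0257624.1)
Conditions: H2 (1 atm), Pd(OH)2/C, THF/MeOH/H2O, rt
Reagents that add atoms: none
Why: Hydrogenolysis of the nine benzyl ethers under neutral conditions; the pyran C2–O1 bonds and the diarylmethine C4–C8 bonds are not expected to cleave at ambient pressure, and the polyphenol meets neither acid nor base.

## Compound list

1 | 4-(benzyloxy)benzaldehyde | O=Cc1ccc(OCc2ccccc2)cc1 | starting material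
2 | (±)-1-[4-(benzyloxy)phenyl]prop-2-en-1-ol (racemic) | OC(C=C)c1ccc(OCc2ccccc2)cc1 | intermediate
3 | (S)-[4-(benzyloxy)phenyl][(R)-oxiran-2-yl]methanol | O[C@@H](c1ccc(OCc2ccccc2)cc1)[C@@H]1OC1 | intermediate
4 | 3,5-bis(benzyloxy)phenol | Oc1cc(OCc2ccccc2)cc(OCc2ccccc2)c1 | starting material
5 | (R)-2-{(R)-[4-(benzyloxy)phenyl][3,5-bis(benzyloxy)phenoxy]methyl}oxirane | c1ccccc1COc1cc(OCc2ccccc2)cc(O[C@H](c2ccc(OCc3ccccc3)cc2)[C@@H]2OC2)c1 | intermediate
6 | (2R,3R)-5,7-bis(benzyloxy)-2-[4-(benzyloxy)phenyl]chroman-3-ol | c1c(OCc3ccccc3)cc(OCc3ccccc3)c2c1O[C@H](c1ccc(OCc3ccccc3)cc1)[C@H](O)C2 | intermediate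
7 | (2R,3R)-3,5,7-tris(benzyloxy)-2-[4-(benzyloxy)phenyl]chromane | c1c(OCc3ccccc3)cc(OCc3ccccc3)c2c1O[C@H](c1ccc(OCc3ccccc3)cc1)[C@H](OCc3ccccc3)C2 | intermediate
8 | (2R,3R)-3,5,7-tris(benzyloxy)-2-[4-(benzyloxy)phenyl]-8-bromochromane | Brc1c(OCc3ccccc3)cc(OCc3ccccc3)c2c1O[C@H](c1ccc(OCc3ccccc3)cc1)[C@H](OCc3ccccc3)C2 | intermediate
9 | (2R,3R)-3,5,7-tris(benzyloxy)-2-[4-(benzyloxy)phenyl]chroman-8-yllithium (not isolated) | [Li]c1c(OCc3ccccc3)cc(OCc3ccccc3)c2c1O[C@H](c1ccc(OCc3ccccc3)cc1)[C@H](OCc3ccccc3)C2 | intermediate
10 | lithium (dimethylamino){(2R,3R)-3,5,7-tris(benzyloxy)-2-[4-(benzyloxy)phenyl]chroman-8-yl}methanolate, both epimers at the new carbon (not isolated) | [Li]OC(N(C)C)c1c(OCc3ccccc3)cc(OCc3ccccc3)c2c1O[C@H](c1ccc(OCc3ccccc3)cc1)[C@H](OCc3ccccc3)C2 | intermediate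
11 | (2R,3R)-3,5,7-tris(benzyloxy)-2-[4-(benzyloxy)phenyl]chromane-8-carbaldehyde | O=Cc1c(OCc3ccccc3)cc(OCc3ccccc3)c2c1O[C@H](c1ccc(OCc3ccccc3)cc1)[C@H](OCc3ccccc3)C2 | intermediate
12 | 4'-(benzyloxy)acetophenone | CC(=O)c1ccc(OCc2ccccc2)cc1 | starting material
13 | (E)-1-[4-(benzyloxy)phenyl]-3-{(2R,3R)-3,5,7-tris(benzyloxy)-2-[4-(benzyloxy)phenyl]chroman-8-yl}prop-2-en-1-one | O=C(/C=C/c1c(OCc3ccccc3)cc(OCc3ccccc3)c2c1O[C@H](c1ccc(OCc3ccccc3)cc1)[C@H](OCc3ccccc3)C2)c1ccc(OCc3ccccc3)cc1 | intermediate
14 | [4-(benzyloxy)phenyl]{(2R,3S)-3-[(2R,3R)-3,5,7-tris(benzyloxy)-2-(4-benzyloxyphenyl)chroman-8-yl]oxiran-2-yl}methanone | O=C(c1ccc(OCc3ccccc3)cc1)[C@@H]1O[C@H]1c1c(OCc3ccccc3)cc(OCc3ccccc3)c2c1O[C@H](c1ccc(OCc3ccccc3)cc1)[C@H](OCc3ccccc3)C2 | intermediate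
15 | (S)-[4-(benzyloxy)phenyl]{(2S,3S)-3-[(2R,3R)-3,5,7-tris(benzyloxy)-2-(4-benzyloxyphenyl)chroman-8-yl]oxiran-2-yl}methanol (anti) | O[C@@H](c1ccc(OCc3ccccc3)cc1)[C@@H]1O[C@H]1c1c(OCc3ccccc3)cc(OCc3ccccc3)c2c1O[C@H](c1ccc(OCc3ccccc3)cc1)[C@H](OCc3ccccc3)C2 | intermediate
16 | 4'-(benzyloxy)-2'-hydroxyacetophenone | CC(=O)c1ccc(OCc2ccccc2)cc1O | starting material
17 | (E)-1-[4-(benzyloxy)-2-hydroxyphenyl]-3-[4-(benzyloxy)phenyl]prop-2-en-1-one | O=C(/C=C/c1ccc(OCc2ccccc2)cc1)c1ccc(OCc2ccccc2)cc1O | intermediate
18 | (±)-7-(benzyloxy)-2-[4-(benzyloxy)phenyl]chroman-4-one (racemic) | O=C1CC(c2ccc(OCc3ccccc3)cc2)Oc2cc(OCc3ccccc3)ccc12 | intermediate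
19 | (2S,4S)-7-(benzyloxy)-2-[4-(benzyloxy)phenyl]chroman-4-ol | c1ccccc1COc1ccc([C@@H]2C[C@H](O)c3ccc(OCc4ccccc4)cc3O2)cc1 | intermediate
20 | 3,5-bis(benzyloxy)-2-{(2S,4R)-7-(benzyloxy)-2-[4-(benzyloxy)phenyl]chroman-4-yl}phenol | c1ccccc1COc1ccc([C@@H]2C[C@@H](c3c(O)cc(OCc4ccccc4)cc3OCc4ccccc4)c3ccc(OCc4ccccc4)cc3O2)cc1 | intermediate
21 | aryl ether precursor: ether of 20 with the (R)-carbon bearing 4-(benzyloxy)phenyl and the (2R,3S)-3-(lower chroman-8-yl)oxiran-2-yl group | c5ccccc5COc1ccc([C@@H]2C[C@@H](c3c(OCc5ccccc5)cc(OCc5ccccc5)cc3O[C@H](c4ccc(OCc5ccccc5)cc4)[C@@H]4O[C@H]4c3c(OCc5ccccc5)cc(OCc5ccccc5)c4c3O[C@H](c3ccc(OCc5ccccc5)cc3)[C@H](OCc5ccccc5)C4)c3ccc(OCc5ccccc5)cc3O2)cc1 | intermediate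
22 | nona-O-benzyl trimer with free middle 3-OH: upper (2S,4R), middle (2R,3R,4S), lower (2R,3R) | c5ccccc5COc1ccc([C@@H]2C[C@@H](c3c(OCc5ccccc5)cc(OCc5ccccc5)c4c3O[C@H](c3ccc(OCc5ccccc5)cc3)[C@H](O)[C@H]4c3c(OCc5ccccc5)cc(OCc5ccccc5)c4c3O[C@H](c3ccc(OCc5ccccc5)cc3)[C@H](OCc5ccccc5)C4)c3ccc(OCc5ccccc5)cc3O2)cc1 | intermediate
23 | (2S,4R)-4',7-dihydroxyflavan-(4β→8)-(2R,3R,4S)-epiafzelechin-(4β→8)-(2R,3R)-epiafzelechin | Oc1ccc([C@@H]2C[C@@H](c3c(O)cc(O)c4c3O[C@H](c3ccc(O)cc3)[C@H](O)[C@H]4c3c(O)cc(O)c4c3O[C@H](c3ccc(O)cc3)[C@H](O)C4)c3ccc(O)cc3O2)cc1 | target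

## Step count and risk

Total step count: 17. Longest linear sequence: 13 steps (1 to 10, then 15, 16 and 17); the branch to 20 has 4 steps (11 to 14).

Least certain steps:

Step 16 (key step). The most likely failure is that the opened epoxide undergoes a 1,2-hydride shift to a benzyl ketone, or that the 4-benzyloxybenzylic C2–O aryl ether ionises, before the crowded C4–C4a bond can form. The cation next to the trioxygenated lower ring is long-lived, and the closure has to bring a diarylmethine carbon against the C5 benzyloxy group. The fallback changes the order of bond formation. It sets out from 15 and 20 and returns at 22. The epoxide of 15 is opened at its benzylic carbon by the carbon ortho to the hydroxyl of 20 in an intermolecular Friedel–Crafts alkylation (BF3·OEt2 at low temperature or hexafluoroisopropanol as solvent), which gives the C-alkylated triol F1 with inversion at C4. An intramolecular Mitsunobu etherification (PPh3, DIAD) of the phenol onto the benzylic C2 carbinol then closes the pyran with inversion at C2 and gives 22.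

Step 15. The likely failure is slow capture of the oxyphosphonium by the phenol, whose hydroxyl sits next to the bulky flavan-4-yl group, so that ionisation of the para-benzyloxybenzylic centre (loss of inversion, elimination or epoxide participation) takes over. The fallback attaches the upper unit last. It sets out from 15 and 4 and returns at 22. Mitsunobu coupling of 15 with the unhindered phenol 4 gives the aryl glycidyl ether F2, and the same BF3·OEt2 closure as in step 16 gives the dimer F3 with a free C8 on its upper ring. Friedel–Crafts alkylation of F3 with the C4 cation from 19 (BF3·OEt2, −40 °C) then gives 22; it is expected to occur at the accessible C8 of the terminal unit, as in chain extension of 4→8 oligomers, and anti to the 2-aryl group.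

Step 9. The likely failure is low conversion together with poor facial control, because the β-carbon is deactivated by the donor ring and shielded by two ortho oxygens, so that conjugate addition of hydroperoxide inside the polypeptide is slow. The fallback replaces nucleophilic by hydroxyl-directed electrophilic epoxidation. It sets out from 13 and returns at 15, bypassing 14. Luche reduction (NaBH4, CeCl3·7H2O, MeOH/THF, −78 °C) gives the allylic alcohol F4 as a pair of carbinol epimers. Epoxidation with Ti(OiPr)4, L-(+)-DIPT and t-BuOOH at −20 °C, in the sense established in step 2, should convert the (R)-carbinol epimer rapidly into the erythro epoxy alcohol 15. The slow epimer is recovered and oxidised back to 13 with MnO2.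

Step 14. The likely failure is alkylation of 4 through its para carbon (between the two benzyloxy groups) or a second alkylation of 20, since the cation is unselective toward such an electron-rich ring; incomplete 2,4-trans selectivity is a lesser concern. The fallback removes the regiochemical choice by symmetry. It sets out from 19 and returns at 20. Friedel–Crafts alkylation of free phloroglucinol (in excess) with 19 gives the triol F5, in which every ring carbon is equivalent before reaction. Controlled benzylation (BnBr, 2 equiv, K2CO3, DMF) should take the unhindered para hydroxyl and one of the two equivalent ortho hydroxyls, giving 20 after separation from under- and over-benzylated material.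

Further compounds

F1 | step 16 | 3,5-bis(benzyloxy)-2-[(2S,4R)-7-(benzyloxy)-2-(4-benzyloxyphenyl)chroman-4-yl]-6-{1-[(2R,3R)-3,5,7-tris(benzyloxy)-2-(4-benzyloxyphenyl)chroman-8-yl]-2,3-dihydroxy-3-[4-(benzyloxy)phenyl]propyl}phenol (chain carbons configured as C4 and C3 of 22 and as the carbinol of 15) | c5ccccc5COc1ccc([C@@H]2C[C@@H](c3c(OCc5ccccc5)cc(OCc5ccccc5)c([C@H](c6c(OCc5ccccc5)cc(OCc5ccccc5)c7c6O[C@H](c6ccc(OCc5ccccc5)cc6)[C@H](OCc5ccccc5)C7)[C@@H](O)[C@@H](O)c6ccc(OCc5ccccc5)cc6)c3O)c3ccc(OCc5ccccc5)cc3O2)cc1
F2 | step 15 | (2R,3S)-2-{(R)-[4-(benzyloxy)phenyl][3,5-bis(benzyloxy)phenoxy]methyl}-3-[(2R,3R)-3,5,7-tris(benzyloxy)-2-(4-benzyloxyphenyl)chroman-8-yl]oxirane | c1ccccc1COc1cc(OCc2ccccc2)cc(O[C@H](c2ccc(OCc3ccccc3)cc2)[C@@H]2O[C@H]2c2c(OCc3ccccc3)cc(OCc3ccccc3)c4c2O[C@H](c2ccc(OCc3ccccc3)cc2)[C@H](OCc3ccccc3)C4)c1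
F3 | step 15 | hepta-O-benzyl epiafzelechin-(4β→8)-epiafzelechin with free upper 3-OH (22 without the flavan on C8) | c1c(OCc3ccccc3)cc(OCc3ccccc3)c2c1O[C@H](c1ccc(OCc3ccccc3)cc1)[C@H](O)[C@H]2c1c(OCc3ccccc3)cc(OCc3ccccc3)c2c1O[C@H](c1ccc(OCc3ccccc3)cc1)[C@H](OCc3ccccc3)C2
F4 | step 9 | (E)-1-[4-(benzyloxy)phenyl]-3-{(2R,3R)-3,5,7-tris(benzyloxy)-2-[4-(benzyloxy)phenyl]chroman-8-yl}prop-2-en-1-ol (both carbinol epimers) | OC(/C=C/c1c(OCc3ccccc3)cc(OCc3ccccc3)c2c1O[C@H](c1ccc(OCc3ccccc3)cc1)[C@H](OCc3ccccc3)C2)c1ccc(OCc3ccccc3)cc1
F5 | step 14 | 2-{(2S,4R)-7-(benzyloxy)-2-[4-(benzyloxy)phenyl]chroman-4-yl}benzene-1,3,5-triol | c1ccccc1COc1ccc([C@@H]2C[C@@H](c3c(O)cc(O)cc3O)c3ccc(OCc4ccccc4)cc3O2)cc1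
A1 | alternative 1 | (2S,4S)-7-(benzyloxy)-2-[4-(benzyloxy)phenyl]-4-[(triisopropylsilyloxy)ethynyl]chromane (2,4-trans) | c1ccccc1COc1ccc([C@@H]2C[C@@H](C#CO[Si](C(C)C)(C(C)C)C(C)C)c3ccc(OCc4ccccc4)cc3O2)cc1
A2 | alternative 1 | 3-(benzyloxy)-4-{(E)-3-[4-(benzyloxy)phenyl]prop-2-en-1-yl}cyclobut-2-en-1-one (racemic) | O=C1C=C(OCc2ccccc2)C1C/C=C/c1ccc(OCc2ccccc2)cc1
A3 | alternative 1 | 3-(benzyloxy)-2-{(E)-3-[4-(benzyloxy)phenyl]prop-2-en-1-yl}-6-{(2S,4R)-7-(benzyloxy)-2-[4-(benzyloxy)phenyl]chroman-4-yl}-5-(triisopropylsilyloxy)phenol | c5ccccc5COc1ccc([C@@H]2C[C@@H](c3c(O)c(C/C=C/c4ccc(OCc5ccccc5)cc4)c(OCc5ccccc5)cc3O[Si](C(C)C)(C(C)C)C(C)C)c3ccc(OCc5ccccc5)cc3O2)cc1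
A4 | alternative 2 | benzylated upper–middle dimer whose middle C4 carries a CH bonded to C6 of a (2S)-2-[4-(benzyloxy)phenyl]-2,3-dihydro-4H-pyran-4-one and to a 3-oxobutanoate methyl ester chain (the CH centre unassigned) | c5ccccc5COc1ccc([C@@H]2C[C@@H](c3c(OCc5ccccc5)cc(OCc5ccccc5)c4c3O[C@H](c3ccc(OCc5ccccc5)cc3)[C@H](OCc5ccccc5)[C@H]4C(C(=O)CC(=O)OC)C3=CC(=O)C[C@@H](c6ccc(OCc5ccccc5)cc6)O3)c3ccc(OCc5ccccc5)cc3O2)cc1
A5 | alternative 2 | benzylated upper–middle dimer bonded through middle C4 to C8 of (2S)-4'-O-benzyl-5,7-dihydroxyflavanone | c5ccccc5COc1ccc([C@@H]2C[C@@H](c3c(OCc5ccccc5)cc(OCc5ccccc5)c4c3O[C@H](c3ccc(OCc5ccccc5)cc3)[C@H](OCc5ccccc5)[C@H]4c3c(O)cc(O)c4c3O[C@H](c3ccc(OCc5ccccc5)cc3)CC4=O)c3ccc(OCc5ccccc5)cc3O2)cc1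
A6 | alternative 3 | diaryl carbinol: 3,5-bis(benzyloxy)-2-(upper flavan-4-yl)-6-{hydroxy[(2R,3R)-3,5,7-tris(benzyloxy)-2-(4-benzyloxyphenyl)chroman-8-yl]methyl}phenol (carbinol centre unassigned) | c5ccccc5COc1ccc([C@@H]2C[C@@H](c3c(OCc5ccccc5)cc(OCc5ccccc5)c(C(O)c6c(OCc5ccccc5)cc(OCc5ccccc5)c7c6O[C@H](c6ccc(OCc5ccccc5)cc6)[C@H](OCc5ccccc5)C7)c3O)c3ccc(OCc5ccccc5)cc3O2)cc1
A7 | alternative 3 | ortho-quinone methide from A6: 3,5-bis(benzyloxy)-2-(upper flavan-4-yl)-6-[(lower chroman-8-yl)methylidene]cyclohexa-2,4-dien-1-one (alkene geometry unassigned) | c5ccccc5COc1ccc([C@@H]2C[C@@H](C3=C(OCc5ccccc5)C=C(OCc5ccccc5)C(=Cc6c(OCc5ccccc5)cc(OCc5ccccc5)c7c6O[C@H](c6ccc(OCc5ccccc5)cc6)[C@H](OCc5ccccc5)C7)C3=O)c3ccc(OCc5ccccc5)cc3O2)cc1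
A8 | alternative 3 | (Z)-2-[4-(benzyloxy)phenyl]vinyl acetate | CC(=O)O/C=C\c1ccc(OCc2ccccc2)cc1
A9 | alternative 3 | nona-O-benzyl trimer with the middle C3 oxygen as acetate | c5ccccc5COc1ccc([C@@H]2C[C@@H](c3c(OCc5ccccc5)cc(OCc5ccccc5)c4c3O[C@H](c3ccc(OCc5ccccc5)cc3)[C@H](OC(C)=O)[C@H]4c3c(OCc5ccccc5)cc(OCc5ccccc5)c4c3O[C@H](c3ccc(OCc5ccccc5)cc3)[C@H](OCc5ccccc5)C4)c3ccc(OCc5ccccc5)cc3O2)cc1
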